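The ring is numbered C1 (ketone beside carbinol C6), C2 (acyl-bearing), C3 (enol carbon), C4, C5, C6. The cyclohexane-1,3-dione ring is cut at C5–C6 and C2–C3, which splits it into a ketone fragment C6–C1–C2 and an acrylate fragment C3–C4–C5. One Michael–Claisen [3+3] annulation of 1-(benzyloxy)propan-2-one with ethyl acrylate forms both bonds. It exploits that C6 and C2 are the two α-carbons of the C1 ketone and that C3 is a carboxyl-level carbon three atoms from C5. The ring is made racemic; a lipase then selects the R carbinol as its acetate, which also protects it while the (7E,9E)-dienoyl chain, built by Suzuki coupling, is put on C2.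

Key step: step 4

Remark on the chemistry: the 1,3-diones and β-triketones are written as one enol tautomer; the tautomers interconvert, so dione names and enol SMILES mean the same compound. Methyl oct-7-ynoate and 1-(benzyloxy)propan-2-one are taken as purchasable.

**Route**

Step 1
Reactants: 1 dec-1-yne
Product: 3 (E)-1-iododec-1-ene, via (E)-dec-1-enyl(diisobutyl)alane 2 (not isolated)
Conditions: iBu2AlH, hexane, 50 °C; then I2, THF, −50 °C to rt
Reagents that add atoms: iodine, II
Why: Hydroalumination–iodination: syn addition of Al–H to the terminal alkyne places aluminium on C1, and iodinolysis of the C–Al bond goes with retention, so the E iodide should result.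

Step 2
Reactants: 4 methyl oct-7-ynoate
Product: 5 methyl (E)-8-(4,4,5,5-tetramethyl-1,3,2-dioxaborolan-2-yl)oct-7-enoate
Conditions: pinacolborane (1.1 equiv), Cy2BH (10 mol %), neat, rt
Reagents that add atoms: pinacolborane, [H]B1OC(C)(C)C(C)(C)O1
Why: Dialkylborane-catalysed hydroboration of a terminal alkyne with pinacolborane is syn and anti-Markovnikov, giving the E alkenylboronate while the ester is left alone.

Step 3
Reactants: 3 (E)-1-iododec-1-ene; 5 methyl (E)-8-(4,4,5,5-tetramethyl-1,3,2-dioxaborolan-2-yl)oct-7-enoate
Product: 7 (7E,9E)-octadeca-7,9-dienoic acid, via methyl (7E,9E)-octadeca-7,9-dienoate 6 (not isolated)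
Conditions: Pd(PPh3)4 (5 mol %), NaOH (aq., 3 equiv), THF, 60 °C; then HCl (aq.)
Reagents that add atoms: sodium hydroxide, [Na+].[OH-]
Why: Suzuki–Miyaura coupling of two alkenyl partners goes with retention at both double bonds and should give the E,E diene; the aqueous hydroxide then saponifies the methyl ester in the same flask.

Step 4
Reactants: 8 1-(benzyloxy)propan-2-one; 9 ethyl acrylate
Product: 11 4-(benzyloxy)cyclohexane-1,3-dione (racemic), via ethyl 4-(benzyloxy)-5-oxohexanoate 10 (not isolated)
Conditions: KOtBu (2.0 equiv), THF, −10 °C, slow addition of 9, then rt; HCl (aq.)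
Reagents that add atoms: none
Why: This is the consecutive Michael–Claisen (Dieckmann) [3+3] annulation by which α-substituted acetones and acrylates give 4-substituted cyclohexane-1,3-diones. The potassium enolate on the benzyloxy-bearing carbon of 8 adds to the β-carbon of 9 (bond C5–C6), proton transfer moves the enolate to the methyl group of 10, and this carbon attacks the ester (bond C2–C3) in a 6-exo-trig closure made irreversible by deprotonation of the 1,3-dione formed. The one new stereocentre, the benzyloxy carbon, arises from a planar enolate and an achiral acceptor, so nothing controls it and 11 is racemic; its configuration is selected in step 6. The selectivity the step needs is regiochemical, Michael addition at the oxygenated α-carbon and acylation at the methyl carbon and not the reverse: the α-alkoxy methylene is the more acidic site and gives the more substituted, potassium-chelated Z enolate under equilibrating conditions, and after the first bond only the methyl group can close a six-membered ring. Slow addition of 9 to an excess of the enolate at low temperature should hold back a second Michael addition at the now tertiary carbon.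

Step 5
Reactants: 11 4-(benzyloxy)cyclohexane-1,3-dione (racemic)
Product: 12 4-hydroxycyclohexane-1,3-dione (racemic)
Conditions: H2 (1 atm), Pd/C (10 %), EtOAc, rt
Reagents that add atoms: none
Why: Hydrogenolysis of a benzyl ether over Pd/C under neutral conditions at low pressure should leave the enolised 1,3-dione intact.

Step 6
Reactants: 12 4-hydroxycyclohexane-1,3-dione (racemic)
Product: 13 (R)-4-acetoxycyclohexane-1,3-dione
Conditions: Burkholderia cepacia lipase (Amano PS, immobilised), vinyl acetate (3 equiv), THF/MTBE, 30 °C, stopped near 50 % conversion; chromatography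
Reagents that add atoms: vinyl acetate, CC(=O)OC=C
Why: Lipase-catalysed kinetic resolution by irreversible transesterification: by the empirical size rule for secondary alcohols (carbonyl side large, ring CH2 side medium) the R alcohol should be acetylated fast while the S alcohol stays behind and is separated, so the stereocentre is fixed here by the enzyme.

Step 7
Reactants: 13 (R)-4-acetoxycyclohexane-1,3-dione; 7 (7E,9E)-octadeca-7,9-dienoic acid
Product: 15 (R)-4-acetoxy-2-[(7E,9E)-octadeca-7,9-dienoyl]cyclohexane-1,3-dione, via enol ester 14 (not isolated)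
Conditions: DCC (1.1 equiv), DMAP (1.2 equiv), CH2Cl2, 0 °C to rt
Reagents that add atoms: none
Why: Carbodiimide O-acylation of the enol followed by DMAP-mediated 1,3 O-to-C acyl migration, the standard entry to 2-acylcyclohexane-1,3-diones, should place the acyl group on C2, the only carbon between the two carbonyls, while the acetate masks the secondary hydroxyl.

Step 8
Reactants: 15 (R)-4-acetoxy-2-[(7E,9E)-octadeca-7,9-dienoyl]cyclohexane-1,3-dione
Product: 16 (6R)-3,6-dihydroxy-2-[(7E,9E)-octadeca-7,9-dienoyl]cyclohex-2-en-1-one
Conditions: K2CO3 (2 equiv), MeOH, 0 °C; HCl (aq.) to pH 3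
Reagents that add atoms: none
Why: Mild methanolysis should cleave the activated α-acyloxy-ketone acetate while the triketone sits as its potassium enolate, which keeps the C6–H from enolising, so the R centre is retained.

**Compound list**

1 | dec-1-yne | CCCCCCCCC#C | starting material
2 | (E)-dec-1-enyl(diisobutyl)alane | CCCCCCCC/C=C/[Al](CC(C)C)CC(C)C | intermediate (not isolated)
3 | (E)-1-iododec-1-ene | CCCCCCCC/C=C/I | intermediate
4 | methyl oct-7-ynoate | COC(=O)CCCCCC#C | starting material
5 | methyl (E)-8-(4,4,5,5-tetramethyl-1,3,2-dioxaborolan-2-yl)oct-7-enoate | COC(=O)CCCCC/C=C/B1OC(C)(C)C(C)(C)O1 | intermediate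
6 | methyl (7E,9E)-octadeca-7,9-dienoate | CCCCCCCC/C=C/C=C/CCCCCC(=O)OC | intermediate (not isolated)
7 | (7E,9E)-octadeca-7,9-dienoic acid | CCCCCCCC/C=C/C=C/CCCCCC(=O)O | intermediate
8 | 1-(benzyloxy)propan-2-one | CC(=O)COCc1ccccc1 | starting material
9 | ethyl acrylate | C=CC(=O)OCC | starting material
10 | ethyl 4-(benzyloxy)-5-oxohexanoate (racemic) | CCOC(=O)CCC(OCc1ccccc1)C(C)=O | intermediate (not isolated)
11 | 4-(benzyloxy)cyclohexane-1,3-dione (racemic; drawn as 6-(benzyloxy)-3-hydroxycyclohex-2-en-1-one) | OC1=CC(=O)C(OCc2ccccc2)CC1 | intermediate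
12 | 4-hydroxycyclohexane-1,3-dione (racemic; drawn as 3,6-dihydroxycyclohex-2-en-1-one) | OC1=CC(=O)C(O)CC1 | intermediate
13 | (R)-4-acetoxycyclohexane-1,3-dione (drawn as (1R)-4-hydroxy-2-oxocyclohex-3-en-1-yl acetate) | OC1=CC(=O)[C@H](OC(C)=O)CC1 | intermediate
14 | (4R)-4-acetoxy-3-oxocyclohex-1-en-1-yl (7E,9E)-octadeca-7,9-dienoate (the enol ester on the other oxygen would behave alike) | CCCCCCCC/C=C/C=C/CCCCCC(=O)OC1=CC(=O)[C@H](OC(C)=O)CC1 | intermediate (not isolated)
15 | (R)-4-acetoxy-2-[(7E,9E)-octadeca-7,9-dienoyl]cyclohexane-1,3-dione (drawn as (1R)-4-hydroxy-3-[(7E,9E)-octadeca-7,9-dienoyl]-2-oxocyclohex-3-en-1-yl acetate) | CCCCCCCC/C=C/C=C/CCCCCC(=O)C1=C(O)CC[C@@H](OC(C)=O)C1=O | intermediate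
16 | (6R)-3,6-dihydroxy-2-[(7E,9E)-octadeca-7,9-dienoyl]cyclohex-2-en-1-one | CCCCCCCC/C=C/C=C/CCCCCC(=O)C1=C(O)CC[C@@H](O)C1=O | target

**Step count and risks**

Total step count: 8. Longest linear sequence: 5 steps (steps 4 to 8, from compounds 8 and 9).

Steps most likely to fail:

1. Step 4. The first C–C bond may form at the methyl carbon instead of the oxygenated carbon (giving the 2-benzyloxy isomer after ring closure), or a second Michael addition or acrylate oligomerisation may outrun the ring closure. Fallback: a temporary ester tells the two α-positions apart. It sets out from 9. Purchased ethyl 4-(benzyloxy)-3-oxobutanoate is converted into its dianion (NaH, then n-BuLi, THF, 0 °C), which can add to 9 only through its benzyloxy-bearing γ-carbon. On warming, the remaining β-keto ester carbanion closes the ring onto the acrylate ester (Dieckmann) to give ethyl 3-(benzyloxy)-2,6-dioxocyclohexane-1-carboxylate F1. Saponification and acidification (NaOH aq., then HCl, 50 °C) should decarboxylate it, and the route is rejoined at 11.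

2. Step 6. The enzyme may discriminate the enantiomers poorly, or acylation may stall because the polar, acidic dione is a poor substrate. Fallback: covalent resolution through diastereomers. It sets out from 12. (1S)-Camphanic chloride, pyridine and CH2Cl2 should give the two diastereomeric camphanates of the secondary hydroxyl (any enol camphanate is cleaved on aqueous work-up), which are separated by crystallisation or chromatography. The ester of the R alcohol, (1R)-4-hydroxy-2-oxocyclohex-3-en-1-yl (1S,4R)-camphanate F2, takes the place of 13 in the C-acylation with 7 (DCC, DMAP) and should give (1R)-4-hydroxy-3-[(7E,9E)-octadeca-7,9-dienoyl]-2-oxocyclohex-3-en-1-yl (1S,4R)-camphanate F3. K2CO3 in MeOH removes the camphanate, and the route is rejoined at 16.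

3. Step 7. The reaction may stop at the O-acyl enol ester, or the acetate may be lost or scrambled under nucleophilic catalysis. Fallback: acylate the robust ether and resolve last. It sets out from 11. C-acylation of 11 with 7 (DCC, DMAP) should give racemic 4-(benzyloxy)-2-[(7E,9E)-octadeca-7,9-dienoyl]cyclohexane-1,3-dione F4. BCl3 with pentamethylbenzene (CH2Cl2, −78 °C) removes the benzyl group without hydrogenating the diene and should give racemic 3,6-dihydroxy-2-[(7E,9E)-octadeca-7,9-dienoyl]cyclohex-2-en-1-one F5. Lipase PS with vinyl acetate should then acetylate the R enantiomer, and the route is rejoined at 15.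

**Further compounds**

F1 | step 4 | ethyl 3-(benzyloxy)-2,6-dioxocyclohexane-1-carboxylate (racemic, enol form) | CCOC(=O)C1=C(O)CCC(OCc2ccccc2)C1=O
F2 | step 6 | (1R)-4-hydroxy-2-oxocyclohex-3-en-1-yl (1S,4R)-4,7,7-trimethyl-3-oxo-2-oxabicyclo[2.2.1]heptane-1-carboxylate | O=C(O[C@@H]3CCC(O)=CC3=O)[C@@]12CC[C@@](C)(C(=O)O1)C2(C)C
F3 | step 6 | (1R)-4-hydroxy-3-[(7E,9E)-octadeca-7,9-dienoyl]-2-oxocyclohex-3-en-1-yl (1S,4R)-4,7,7-trimethyl-3-oxo-2-oxabicyclo[2.2.1]heptane-1-carboxylate | CCCCCCCC/C=C/C=C/CCCCCC(=O)C1=C(O)CC[C@@H](OC(=O)[C@@]23CC[C@@](C)(C(=O)O2)C3(C)C)C1=O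
F4 | step 7 | 4-(benzyloxy)-2-[(7E,9E)-octadeca-7,9-dienoyl]cyclohexane-1,3-dione (racemic, enol form) | CCCCCCCC/C=C/C=C/CCCCCC(=O)C1=C(O)CCC(OCc2ccccc2)C1=O
F5 | step 7 | 3,6-dihydroxy-2-[(7E,9E)-octadeca-7,9-dienoyl]cyclohex-2-en-1-one (racemic) | CCCCCCCC/C=C/C=C/CCCCCC(=O)C1=C(O)CCC(O)C1=O
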